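Ring A is cut into two acyclic pieces: a four-carbon ketene acetal diene (C2–C5, prenyl already on C3) and a two-carbon ynoate (C6–C1) whose β-carbon already carries the ring B oxygen. One [4+2] benzannulation then forms C5–C6 and C1–C2, closes ring A and places the carboxyl carbon C1 between the C2 hydroxyl and the C6 aryl ether, so the crowded diaryl ether is never made by arylation. The precursors are 1-methoxy-2-prenyl-1-(trimethylsilyloxy)buta-1,3-diene and an allyl 3-aryloxypropiolate with ring B protected as two methoxymethyl ethers. The step exploits the alternating O–C(CO2H)–O array of C2, C1 and C6 in ring A.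

Key step: step 8

Remarks on the chemistry (assumptions):
- Ring A is numbered C1 (carboxyl-bearing), C2 (OH), C3 (prenyl), C6 (aryloxy). Ring B is numbered C1′ (ether oxygen), C2′ (OH), C4′ (CH3), C6′ (CH2OH).
- The ester alkyl group and the ring B acetals are spectators. An allyl ester is chosen because the carboxyl group, flanked on both sides, can then be released at the O–allyl bond under neutral conditions.
- The ring B phenol is made from 3-hydroxy-5-methylbenzoic acid, where the C1′ oxygen is introduced between two directing groups.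
- The ketene acetal geometry is not controlled and is immaterial; the Z isomer is drawn.
- The target has no stereocentre. The two sp3 stereocentres that appear on the way are racemic and are destroyed.

**Step 1**
Reactants: 1 methyl (E)-but-2-enoate (methyl crotonate); 2 1-bromo-3-methylbut-2-ene (prenyl bromide)
Product: 4 methyl 2-ethenyl-5-methylhex-4-enoate (racemic), via lithium dienolate 3 (not isolated)
Conditions: LiN(i-Pr)2, DMPU, THF, −78 °C; then 2, −78 → −20 °C
Reagents that add atoms: none
Why: γ-Deprotonation of the crotonate by the amide–DMPU base gives the extended dienolate, which the allylic bromide alkylates at its α-carbon (deconjugative α-alkylation of an α,β-unsaturated ester); the new stereocentre is racemic and is erased in step 2.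

**Step 2**
Reactants: 4 methyl 2-ethenyl-5-methylhex-4-enoate
Product: 6 (1Z)-1-methoxy-2-(3-methylbut-2-en-1-yl)-1-(trimethylsilyloxy)buta-1,3-diene, via prenylated lithium dienolate 5 (not isolated)
Conditions: LiN(i-Pr)2, THF, −78 °C; Me3SiCl, −78 °C → rt; non-aqueous work-up, distillation
Reagents that add atoms: chlorotrimethylsilane, C[Si](C)(C)Cl
Why: The C–H that is both allylic and α to the ester is removed easily and the dienolate is silylated on oxygen by the hard silyl chloride (silyl ketene acetal formation), which gives the 1,1-dioxygenated diene.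

**Step 3**
Reactants: 7 3-hydroxy-5-methylbenzoic acid
Product: 8 3-(hydroxymethyl)-5-methylphenol
Conditions: BH3·THF, THF, 0 °C → rt; then H2O
Reagents that add atoms: none
Why: Borane reduces the carboxylic acid through its acyloxyborane (chemoselective borane reduction of an acid), and the phenol is returned on aqueous work-up.

**Step 4**
Reactants: 8 3-(hydroxymethyl)-5-methylphenol
Product: 9 1-(methoxymethoxy)-3-[(methoxymethoxy)methyl]-5-methylbenzene
Conditions: NaH, MeOCH2Cl, THF/DMF, 0 °C → rt
Reagents that add atoms: chloromethyl methyl ether, COCCl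
Why: Williamson-type O-alkylation of the phenoxide and the alkoxide with the reactive α-chloro ether installs two methoxymethyl acetals, which direct the next metalation and withstand organolithium reagents.

**Step 5**
Reactants: 9 1-(methoxymethoxy)-3-[(methoxymethoxy)methyl]-5-methylbenzene
Product: 12 2-(methoxymethoxy)-6-[(methoxymethoxy)methyl]-4-methylphenol, via aryllithium 10 (not isolated), via dimethyl arylboronate 11 (not isolated)
Conditions: n-BuLi, TMEDA, Et2O, 0 °C; B(OMe)3, −78 °C → rt; 30% H2O2, aq NaOH, 0 °C
Reagents that add atoms: hydrogen peroxide, OO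
Why: Directed ortho-metalation should occur at the ring C–H that lies between the aryl acetal oxygen and the benzylic acetal oxygen, since both coordinate lithium, and boronation followed by alkaline peroxide oxidation (aryl shift from boron to oxygen) turns that C–Li bond into the C1′–OH bond.

**Step 6**
Reactants: 12 2-(methoxymethoxy)-6-[(methoxymethoxy)methyl]-4-methylphenol; 13 trichloroethylene
Product: 15 2-{[(E)-1,2-dichloroethenyl]oxy}-1-(methoxymethoxy)-3-[(methoxymethoxy)methyl]-5-methylbenzene, via dichloroacetylene 14 (not isolated)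
Conditions: K2CO3, DMF, 70 °C
Reagents that add atoms: none
Why: Base-induced loss of HCl from trichloroethylene gives dichloroacetylene, to which the phenoxide adds in anti fashion (nucleophilic addition to a haloalkyne), and the small linear electrophile should tolerate the two ortho substituents of the phenol.

**Step 7**
Reactants: 15 2-{[(E)-1,2-dichloroethenyl]oxy}-1-(methoxymethoxy)-3-[(methoxymethoxy)methyl]-5-methylbenzene
Product: 18 prop-2-en-1-yl 3-{2-(methoxymethoxy)-6-[(methoxymethoxy)methyl]-4-methylphenoxy}prop-2-ynoate, via chloroalkynyl ether 16 (not isolated), via lithium acetylide 17 (not isolated)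
Conditions: n-BuLi (2.2 equiv), THF, −78 → −40 °C; then transfer into ClCO2CH2CH=CH2, THF, −78 °C
Reagents that add atoms: allyl chloroformate, C=CCOC(=O)Cl
Why: Vinylic deprotonation with loss of LiCl gives the chloroalkynyl ether, chlorine–lithium exchange with the second equivalent gives the lithium aryloxyacetylide (ynol ether synthesis from a dichlorovinyl ether), and acylation by the chloroformate under inverse addition gives the ynoate while limiting a second addition.

**Step 8**
Reactants: 6 (1Z)-1-methoxy-2-(3-methylbut-2-en-1-yl)-1-(trimethylsilyloxy)buta-1,3-diene; 18 prop-2-en-1-yl 3-{2-(methoxymethoxy)-6-[(methoxymethoxy)methyl]-4-methylphenoxy}prop-2-ynoate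
Product: 21 prop-2-en-1-yl 2-hydroxy-6-{2-(methoxymethoxy)-6-[(methoxymethoxy)methyl]-4-methylphenoxy}-3-(3-methylbut-2-en-1-yl)benzoate, via cycloadduct ketal 19 (not isolated), via aryl trimethylsilyl ether 20 (not isolated)
Conditions: 6 (2 equiv), PhMe, 100 °C, sealed tube; then 0.5 M aq HCl, THF, 0 °C
Reagents that add atoms: none
Why: Proposed new method: the terminal CH2 of diene 6 (future C5) is its nucleophilic end and the aryloxy-bearing β-carbon of ynoate 18 (future C6) is the electrophilic end of a push–pull alkyne, so C5–C6 bonding should lead and the acetal carbon (C2) should close onto the ester-bearing α-carbon (C1) in an asynchronous Diels–Alder or Michael–ring-closure sequence to cyclohexa-1,4-diene ketal 19, which aromatises by 1,4-elimination of methanol to silyl ether 20 and is desilylated on acidic work-up. The closest known reaction type is the benzannulation of 1-alkoxy-1-silyloxybuta-1,3-dienes with propiolates and acetylenedicarboxylates to salicylates; an oxygen-substituted propiolate has not been shown in it, and because its donor lowers the electrophilicity the step is run hot with an excess of diene. Ring A is closed by intermolecular [4+2] cycloaddition of the four-carbon diene with the two-carbon alkyne, both new bonds arising in the same operation. No stereocentre is set, since the ketal carbon of 19 forms as a racemate and becomes the planar C2 of the arene. The step needs the regioselectivity that places the ester carbon between the two oxygens, and the substrate secures it because the ester and the aryloxy group polarise the alkyne in the same direction and the diene has a single nucleophilic terminus. Loss of methanol in preference to silanol is supported by the acidic work-up, which hydrolyses any surviving mixed ketal to the dienone tautomer of the phenol.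

**Step 9**
Reactants: 21 prop-2-en-1-yl 2-hydroxy-6-{2-(methoxymethoxy)-6-[(methoxymethoxy)methyl]-4-methylphenoxy}-3-(3-methylbut-2-en-1-yl)benzoate
Product: 22 prop-2-en-1-yl 2-hydroxy-6-[2-hydroxy-6-(hydroxymethyl)-4-methylphenoxy]-3-(3-methylbut-2-en-1-yl)benzoate
Conditions: 2 M HCl, MeOH–THF, 40 °C
Reagents that add atoms: none
Why: Acid-catalysed transacetalisation with methanol (methoxymethyl ether cleavage) frees the C2′ phenol and the benzylic alcohol, while the flanked allyl ester resists transesterification and the C2 hydroxyl, hydrogen-bonded to the ester carbonyl, should be slow to add to the prenyl alkene.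

**Step 10**
Reactants: 22 prop-2-en-1-yl 2-hydroxy-6-[2-hydroxy-6-(hydroxymethyl)-4-methylphenoxy]-3-(3-methylbut-2-en-1-yl)benzoate
Product: 23 2-hydroxy-6-[2-hydroxy-6-(hydroxymethyl)-4-methylphenoxy]-3-(3-methylbut-2-en-1-yl)benzoic acid (target)
Conditions: Pd(PPh3)4 (5 mol %), morpholine, THF, rt; then cold aq citric acid
Reagents that add atoms: none
Why: Zerovalent palladium ionises the ester at the O–allyl bond to a π-allyl complex that morpholine captures (Tsuji–Trost deallylation), so the acid is released without attack at the shielded acyl carbon and without acid or heat that could cause decarboxylation, chroman formation or lactonisation onto the ring B alcohol.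

**Compound list**
1 | methyl (E)-but-2-enoate (methyl crotonate) | C/C=C/C(=O)OC | starting material
2 | 1-bromo-3-methylbut-2-ene (prenyl bromide) | CC(C)=CCBr | starting material
3 | lithium 1-methoxybuta-1,3-dien-1-olate (enolate geometry undefined) | C=CC=C(OC)O[Li] | intermediate (not isolated)
4 | methyl 2-ethenyl-5-methylhex-4-enoate (racemic) | C=CC(CC=C(C)C)C(=O)OC | intermediate
5 | lithium 1-methoxy-2-(3-methylbut-2-en-1-yl)buta-1,3-dien-1-olate (enolate geometry undefined) | C=CC(CC=C(C)C)=C(OC)O[Li] | intermediate (not isolated)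
6 | (1Z)-1-methoxy-2-(3-methylbut-2-en-1-yl)-1-(trimethylsilyloxy)buta-1,3-diene | C=C/C(CC=C(C)C)=C(/OC)O[Si](C)(C)C | intermediate
7 | 3-hydroxy-5-methylbenzoic acid | Cc1cc(O)cc(C(=O)O)c1 | starting material
8 | 3-(hydroxymethyl)-5-methylphenol | Cc1cc(O)cc(CO)c1 | intermediate
9 | 1-(methoxymethoxy)-3-[(methoxymethoxy)methyl]-5-methylbenzene | COCOCc1cc(C)cc(OCOC)c1 | intermediate
10 | {2-(methoxymethoxy)-6-[(methoxymethoxy)methyl]-4-methylphenyl}lithium | [Li]c1c(OCOC)cc(C)cc1COCOC | intermediate (not isolated)
11 | dimethyl {2-(methoxymethoxy)-6-[(methoxymethoxy)methyl]-4-methylphenyl}boronate | COB(OC)c1c(OCOC)cc(C)cc1COCOC | intermediate (not isolated)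
12 | 2-(methoxymethoxy)-6-[(methoxymethoxy)methyl]-4-methylphenol | COCOCc1cc(C)cc(OCOC)c1O | intermediate
13 | trichloroethylene | ClC=C(Cl)Cl | starting material
14 | dichloroacetylene | ClC#CCl | intermediate (not isolated)
15 | 2-{[(E)-1,2-dichloroethenyl]oxy}-1-(methoxymethoxy)-3-[(methoxymethoxy)methyl]-5-methylbenzene | Cl/C=C(/Cl)Oc1c(OCOC)cc(C)cc1COCOC | intermediate
16 | 2-[(chloroethynyl)oxy]-1-(methoxymethoxy)-3-[(methoxymethoxy)methyl]-5-methylbenzene | ClC#COc1c(OCOC)cc(C)cc1COCOC | intermediate (not isolated)
17 | ({2-(methoxymethoxy)-6-[(methoxymethoxy)methyl]-4-methylphenoxy}ethynyl)lithium | [Li]C#COc1c(OCOC)cc(C)cc1COCOC | intermediate (not isolated)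
18 | prop-2-en-1-yl 3-{2-(methoxymethoxy)-6-[(methoxymethoxy)methyl]-4-methylphenoxy}prop-2-ynoate | C=CCOC(=O)C#COc1c(OCOC)cc(C)cc1COCOC | intermediate
19 | prop-2-en-1-yl 6-methoxy-2-{2-(methoxymethoxy)-6-[(methoxymethoxy)methyl]-4-methylphenoxy}-5-(3-methylbut-2-en-1-yl)-6-(trimethylsilyloxy)cyclohexa-1,4-diene-1-carboxylate (racemic) | C=CCOC(=O)C1=C(Oc2c(OCOC)cc(C)cc2COCOC)CC=C(CC=C(C)C)C1(OC)O[Si](C)(C)C | intermediate (not isolated)
20 | prop-2-en-1-yl 6-{2-(methoxymethoxy)-6-[(methoxymethoxy)methyl]-4-methylphenoxy}-3-(3-methylbut-2-en-1-yl)-2-(trimethylsilyloxy)benzoate | C=CCOC(=O)c1c(O[Si](C)(C)C)c(CC=C(C)C)ccc1Oc1c(OCOC)cc(C)cc1COCOC | intermediate (not isolated)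
21 | prop-2-en-1-yl 2-hydroxy-6-{2-(methoxymethoxy)-6-[(methoxymethoxy)methyl]-4-methylphenoxy}-3-(3-methylbut-2-en-1-yl)benzoate | C=CCOC(=O)c1c(O)c(CC=C(C)C)ccc1Oc1c(OCOC)cc(C)cc1COCOC | intermediate
22 | prop-2-en-1-yl 2-hydroxy-6-[2-hydroxy-6-(hydroxymethyl)-4-methylphenoxy]-3-(3-methylbut-2-en-1-yl)benzoate | C=CCOC(=O)c1c(O)c(CC=C(C)C)ccc1Oc1c(O)cc(C)cc1CO | intermediate
23 | 2-hydroxy-6-[2-hydroxy-6-(hydroxymethyl)-4-methylphenoxy]-3-(3-methylbut-2-en-1-yl)benzoic acid | CC(C)=CCc1ccc(Oc2c(O)cc(C)cc2CO)c(C(=O)O)c1O | target

**Step count**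
Total step count: 10. Longest linear sequence: 8 steps (steps 3–10, from 7 to 23); the diene branch (steps 1–2) joins at step 8.

**Steps most likely to fail**

1. Step 8. The donor-substituted ynoate may react too slowly, so that thermal decay of the diene (silyl migration, hydrolysis, oligomerisation) outruns cycloaddition. The adduct may also aromatise by loss of silanol and leave a methyl ether. The fallback uses known chemistry, sets out from 6 and 12 and returns at 22.
   - Propiolic acid is O-allylated (allyl bromide, K2CO3, DMF) to allyl propiolate F1.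
   - F1 is brominated at the alkyne terminus (N-bromosuccinimide, AgNO3 cat., acetone) to allyl 3-bromopropiolate F2, a strongly electrophilic, established Diels–Alder dienophile whose ester directs the regiochemistry as in the parent propiolate.
   - With 6 (PhMe, rt to 60 °C, then dilute acid) F2 should give, through the bromo cycloadduct F3 and the bromoaryl trimethylsilyl ether F4, allyl 6-bromo-2-hydroxy-3-(3-methylbut-2-en-1-yl)benzoate F5.
   - The C2 hydroxyl is capped (MeOCH2Cl, i-Pr2NEt, CH2Cl2) to give the bromoaryl methoxymethyl ether F6.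
   - The ring B oxygen is attached by Ullmann ether coupling of F6 with 12 (copper monoiodide CuI, picolinic acid, K3PO4, DMSO, 90 °C), the ortho ester activating the bromide, to give the tris(methoxymethyl) diaryl ether F7.
   - Methanolic HCl as in step 9 removes all three acetals and delivers 22.

2. Step 7. A second acetylide may add to the newly formed ynoate, butyllithium may attack ring B, and the push–pull alkyne may hydrate during isolation. The fallback sets out from 15 and returns at 18.
   - n-BuLi (2.2 equiv, THF, −78 → −40 °C) converts 15 through 16 into 17, which is protonated (MeOH, −78 °C) to the terminal aryl ethynyl ether F8, a neutral compound that can be purified quickly.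
   - Relithiation (n-BuLi, THF, −78 °C) regenerates 17, which is carboxylated with dry CO2 to the lithium ynoate salt F9; this carboxylate cannot accept a second acetylide.
   - O-Alkylation of F9 in the same flask (allyl bromide, DMF, rt) gives 18.

3. Step 9. The acid may cyclise the prenyl group onto the C2 hydroxyl (chroman formation), add HCl or methanol to the alkene, or ionise the ring B benzylic carbon, while the slower benzylic acetal is still being cleaved. The fallback sets out from 15 and returns at 22; it moves the acid step to a point where neither the prenyl group nor ring A exists and ends with fluoride.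
   - Methanolic HCl (40 °C) cleaves both acetals of 15 to the dichlorovinyl ether diol F10.
   - F10 is silylated (t-BuMe2SiCl, imidazole, DMF) to the bis(silyl) dichlorovinyl ether F11; with no free neighbouring phenoxide left, silyl migration between the ring B oxygens is excluded.
   - n-BuLi and allyl chloroformate as in step 7 give, through the silyl-protected chloroalkynyl ether F12 and the silyl-protected lithium acetylide F13, the silyl-protected ynoate F14.
   - Benzannulation with 6 as in step 8 gives, through the silyl-protected cycloadduct F15 and the aryl trimethylsilyl ether F16, the silyl-protected salicylate F17.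
   - Buffered fluoride (Bu4NF, AcOH, THF, 0 °C → rt) removes both tert-butyldimethylsilyl groups from F17 to give 22.

**Further compounds**
F1 | step 8 | prop-2-en-1-yl prop-2-ynoate (allyl propiolate) | C#CC(=O)OCC=C
F2 | step 8 | prop-2-en-1-yl 3-bromoprop-2-ynoate | BrC#CC(=O)OCC=C
F3 | step 8 | prop-2-en-1-yl 2-bromo-6-methoxy-5-(3-methylbut-2-en-1-yl)-6-(trimethylsilyloxy)cyclohexa-1,4-diene-1-carboxylate (racemic) | C=CCOC(=O)C1=C(Br)CC=C(CC=C(C)C)C1(OC)O[Si](C)(C)C
F4 | step 8 | prop-2-en-1-yl 6-bromo-3-(3-methylbut-2-en-1-yl)-2-(trimethylsilyloxy)benzoate | C=CCOC(=O)c1c(O[Si](C)(C)C)c(CC=C(C)C)ccc1Br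
F5 | step 8 | prop-2-en-1-yl 6-bromo-2-hydroxy-3-(3-methylbut-2-en-1-yl)benzoate | C=CCOC(=O)c1c(O)c(CC=C(C)C)ccc1Br
F6 | step 8 | prop-2-en-1-yl 6-bromo-2-(methoxymethoxy)-3-(3-methylbut-2-en-1-yl)benzoate | C=CCOC(=O)c1c(OCOC)c(CC=C(C)C)ccc1Br
F7 | step 8 | prop-2-en-1-yl 2-(methoxymethoxy)-6-{2-(methoxymethoxy)-6-[(methoxymethoxy)methyl]-4-methylphenoxy}-3-(3-methylbut-2-en-1-yl)benzoate | C=CCOC(=O)c1c(OCOC)c(CC=C(C)C)ccc1Oc1c(OCOC)cc(C)cc1COCOC
F8 | step 7 | 2-(ethynyloxy)-1-(methoxymethoxy)-3-[(methoxymethoxy)methyl]-5-methylbenzene | C#COc1c(OCOC)cc(C)cc1COCOC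
F9 | step 7 | lithium 3-{2-(methoxymethoxy)-6-[(methoxymethoxy)methyl]-4-methylphenoxy}prop-2-ynoate | [Li+].[O-]C(=O)C#COc1c(OCOC)cc(C)cc1COCOC
F10 | step 9 | 2-{[(E)-1,2-dichloroethenyl]oxy}-3-(hydroxymethyl)-5-methylphenol | Cl/C=C(/Cl)Oc1c(O)cc(C)cc1CO
F11 | step 9 | tert-butyl{[3-(tert-butyldimethylsilyloxy)-2-{[(E)-1,2-dichloroethenyl]oxy}-5-methylphenyl]methoxy}dimethylsilane | Cl/C=C(/Cl)Oc1c(O[Si](C)(C)C(C)(C)C)cc(C)cc1CO[Si](C)(C)C(C)(C)C
F12 | step 9 | tert-butyl{[3-(tert-butyldimethylsilyloxy)-2-[(chloroethynyl)oxy]-5-methylphenyl]methoxy}dimethylsilane | ClC#COc1c(O[Si](C)(C)C(C)(C)C)cc(C)cc1CO[Si](C)(C)C(C)(C)C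
F13 | step 9 | ({2-(tert-butyldimethylsilyloxy)-6-[(tert-butyldimethylsilyloxy)methyl]-4-methylphenoxy}ethynyl)lithium | [Li]C#COc1c(O[Si](C)(C)C(C)(C)C)cc(C)cc1CO[Si](C)(C)C(C)(C)C
F14 | step 9 | prop-2-en-1-yl 3-{2-(tert-butyldimethylsilyloxy)-6-[(tert-butyldimethylsilyloxy)methyl]-4-methylphenoxy}prop-2-ynoate | C=CCOC(=O)C#COc1c(O[Si](C)(C)C(C)(C)C)cc(C)cc1CO[Si](C)(C)C(C)(C)C
F15 | step 9 | prop-2-en-1-yl 2-{2-(tert-butyldimethylsilyloxy)-6-[(tert-butyldimethylsilyloxy)methyl]-4-methylphenoxy}-6-methoxy-5-(3-methylbut-2-en-1-yl)-6-(trimethylsilyloxy)cyclohexa-1,4-diene-1-carboxylate (racemic) | C=CCOC(=O)C1=C(Oc2c(O[Si](C)(C)C(C)(C)C)cc(C)cc2CO[Si](C)(C)C(C)(C)C)CC=C(CC=C(C)C)C1(OC)O[Si](C)(C)C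
F16 | step 9 | prop-2-en-1-yl 6-{2-(tert-butyldimethylsilyloxy)-6-[(tert-butyldimethylsilyloxy)methyl]-4-methylphenoxy}-3-(3-methylbut-2-en-1-yl)-2-(trimethylsilyloxy)benzoate | C=CCOC(=O)c1c(O[Si](C)(C)C)c(CC=C(C)C)ccc1Oc1c(O[Si](C)(C)C(C)(C)C)cc(C)cc1CO[Si](C)(C)C(C)(C)C
F17 | step 9 | prop-2-en-1-yl 6-{2-(tert-butyldimethylsilyloxy)-6-[(tert-butyldimethylsilyloxy)methyl]-4-methylphenoxy}-2-hydroxy-3-(3-methylbut-2-en-1-yl)benzoate | C=CCOC(=O)c1c(O)c(CC=C(C)C)ccc1Oc1c(O[Si](C)(C)C(C)(C)C)cc(C)cc1CO[Si](C)(C)C(C)(C)C
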